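The runs were computed on assumed constants; the scatter is artificial.

- In a one-step world each unit of reagent makes a unit of target and the count stops, so your hunch that feeding changes nothing would be fair. But birch already shows 29.5% side product at 40.0 h, so target goes on reacting.

| setting | birch | elm | alder | Tuesday's | Sunday's | Wednesday's | Friday's |
|---|---|---|---|---|---|---|---|
| starting material | 0.064 M | 0.064 M | 0.064 M | 0.064 M | 0.064 M | 0.064 M (fed, over 15 h) | 0.064 M |
| reagent | 0.50 equiv | 0.25 equiv | 0.38 equiv | 0.500 equiv (fed, over 15 h) | 0.500 equiv (in portions, 5, over 15 h) | 0.500 equiv | 0.500 equiv |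
| second substrate | 1 equiv | 1 equiv | 1 equiv | 1.00 equiv | 1.00 equiv | 1.00 equiv | 1.00 equiv |
| free catalyst | 0.55 mol% | 0.55 mol% | 0.55 mol% | 0.55 mol% | 0.55 mol% | 0.55 mol% | 0.55 mol% |
| added ligand | 0.38 mM | 0.38 mM | 0.38 mM | 0.38 mM | 0.38 mM | 0.38 mM | 0.38 mM |
| remark | run made earlier | run made earlier | run made earlier | all else is in the flask from the start; the feed brings no volume worth counting | first portion at the start, last at 15 h | all else is in the flask from the start; the feed brings no volume worth counting | everything together at the start |
| time |  |  |  | 40 h | 40 h | 40 h | 40 h |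

| run | time / h | side product / % | target / % | starting material / % |
|---|---|---|---|---|
| birch | 6.00 | 3.3 | 17.1 | 82.9 |
| birch | 12.0 | 8.3 | 20.9 | 71.5 |
| birch | 20.0 | 13.5 | 22.6 | 61.6 |
| birch | 25.0 | 20.5 | 22.3 | 56.2 |
| birch | 30.0 | 21.6 | 20.1 | 55.6 |
| birch | 40.0 | 29.5 | 20.5 | 49.4 |
| elm | 3.00 | 0 | 6.7 | 94.0 |
| elm | 10.0 | 3.7 | 11.6 | 87.0 |
| elm | 15.0 | 5.8 | 9.8 | 82.1 |
| elm | 25.0 | 11.7 | 12.3 | 75.9 |
| elm | 40.0 | 17.4 | 10.3 | 72.6 |
| elm | 50.0 | 22.8 | 10.0 | 69.1 |
| alder | 3.00 | 0 | 9.6 | 91.6 |
| alder | 10.0 | 5.1 | 16.9 | 79.3 |
| alder | 15.0 | 9.0 | 15.6 | 74.0 |
| alder | 25.0 | 16.7 | 17.5 | 67.3 |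
| alder | 40.0 | 24.5 | 14.7 | 59.5 |
| alder | 50.0 | 31.7 | 16.2 | 57.4 |

(scatter of a reading: 1 percentage point)

- the flask with the highest amount of side product, in percent of the starting material charged ("all alike" if they lie within 1.5 percentage points) (Tuesday's / Sunday's / Wednesday's / Friday's / all alike)
- final side product, as a percentage of the starting material charged, in Tuesday's
- final side product, as a percentage of the starting material charged, in Sunday's
- final side product, as a percentage of the starting material charged, in Wednesday's
- final side product, as a percentage of the starting material charged, in Friday's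

- a species is counted by the starting material in it: one side product counts as two

- We write the balance of the reagent, the limiting reagent at 0.500 equiv, less than the second substrate. A target takes one reagent, and a side product, counted as two, holds one target. So reagent spent is target plus half the side product, and side product is twice the difference between reagent spent and target.
- We read the spent share at 40.0 h, reagent spent over reagent charged: 70.5% in birch, 76.0% in elm, 70.9% in alder. The mean spent share is 72.5%.
- Friday's repeats birch. With birch's late target reading of 21.0%, our number for Friday's is 30.5%.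
- Of the reagent still standing in birch at 6.00 h, a share of 52.8% is read as spent by 40.0 h, less than the mean spent share. So we expect late reagent in Tuesday's and Sunday's to count for less, and in Wednesday's we expect a like delay from starting material fed over 15 h.
- A gap of 0.75 percentage points of the starting material charged in reagent spent, at equal target, already reaches the margin. We commit to Friday's highest, without separate figures for the fed flasks.
- The forecast gives 24.5%, 25.5%, 24.5% and 28% for Tuesday's, Sunday's, Wednesday's and Friday's, with Friday's highest, since “Each feed delays target”.
- The flasks give 22.3%, 22.6%, 21.8% and 29.7% in that order, so Friday's is highest, against our 30.5%.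

    starting material + target → side product (k = 1.30 × 10⁻⁴ L mol⁻¹ s⁻¹)
    second substrate + reagent + free catalyst → free catalyst + second product (k = 0.0520 L² mol⁻² s⁻¹)
    2 free catalyst → spent catalyst (k = 0.0590 L mol⁻¹ s⁻¹)
    free catalyst + added ligand ⇌ idle complex, settled at all times (K = 1200 L mol⁻¹)
    starting material + reagent + free catalyst → free catalyst + target (k = 1.70 L² mol⁻² s⁻¹)

- Second product takes reagent too, so the balance gains a term. The neighbour of Wednesday's with 0.14 mol% of free catalyst has 60% of its reagent left, a spent share of 39.9%, less than our mean. Taking off the second product leaves 19.0% of the starting material charged. Taking off the target, 12.1%, and doubling gives 13.8%, and that flask holds 13.9% side product.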